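The nucleophile stands to the electrophile at 1.00, and this symmetric charge is the zero of the scale: in the plain second-order picture, which is an assumption and not yet a finding about this flask, one nucleophile for each electrophile takes both down together toward full conversion.

| setting | birch | elm | flask |
|---|---|---|---|
| electrophile | 0.050 M | 0.050 M | 0.050 M |
| nucleophile | 0.050 M | 0.050 M | 0.0500 M |
| buffer base | 0.010 M | 0.010 M | 0.0100 M |
| buffer acid | 0.015 M | 0.022 M | 0.0150 M |
| remark | the very flask that is asked about, followed so far | run made earlier |  |
| time |  |  | 4.0 h |

| run | time / min | electrophile / % | target / % |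
|---|---|---|---|
| birch | 15.0 | 95 | 7 |
| birch | 30.0 | 93 | 9 |
| birch | 40.0 | 88 | 13 |
| birch | 60.0 | 83 | 18 |
| birch | 80.0 | 78 | 20 |
| elm | 8.00 | 95 | 4 |
| elm | 15.0 | 95 | 4 |
| elm | 25.0 | 94 | 6 |
| elm | 50.0 | 86 | 12 |
| elm | 90.0 | 77 | 21 |

(scatter of a reading: 1.5 percentage points)

- the earlier runs do not show the pH; that part of a forecast is a guess

- part of the electrophile that has reacted at 4.0 h
- pH of the solution at 4.0 h

How fast does the flask go? At 80.0 min, birch, the flask itself, reads 78% electrophile, so reacted over remaining is 0.282, and that ratio grows by a read 0.00353 min⁻¹. Elm, with 1.47 times the buffer acid of birch, gives 0.941 of that reading, so within the scatter these runs show no clear step with the buffer ratio.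

What pays for the acid? This reckoning assumes that each reacted electrophile releases one acid. Buffer base then covers 20.0% of the electrophile, reached by the read rate after about 1.18 h, and past that estimated point this reckoning has each further step cost a second nucleophile as protonated nucleophile, which makes the nucleophile the limiting reagent. The quantity to carry is the paid ceiling, (c(nucleophile) + c(buffer base)) / (2 c(electrophile)), the share of electrophile that the charged base and nucleophile can pay for, here 60.0%, lower than the symmetric zero. Integrating the second-order law past that point, with nucleophile falling by 2 per electrophile, gives 42.0% reacted at 4.0 h. The readings show no pH, so this reckoning offers none.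

The forecast says 41% (30% to 52%) and pH 6.5 (4.5 to 8), with the caution: “The main risk is that the reaction releases acid.”

The flask gives 40.7% reacted and pH 7.54.

    electrophile + nucleophile ⇌ acid + target + leaving group (K = 3.60 × 10⁻⁵ M, k = 0.0680 L mol⁻¹ min⁻¹)
    protonated nucleophile ⇌ nucleophile + acid, settled at all times (K = 5.00 × 10⁻⁸ M)
    buffer acid ⇌ buffer base + acid, settled at all times (K = 5.00 × 10⁻¹⁰ M)

Left to 40.0 h, the flask has reacted 58.9%, just under the ceiling of 60.0%, with nucleophile down to 2.14% of its charge. The neighbour flask, charged with 0.020 M of electrophile, has a ceiling by the same reckoning of 150%, above its whole electrophile charge. At 4.00 h that neighbour flask has reacted 50.1%, nothing charged has run out, and 50% of its electrophile and 74% of its nucleophile stand unbound.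

All runs are simulated on assumed constants; scatter was added.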